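**Plan**

- Retrosynthesis: the C1 hydroxyl of ring A is traced back to a formyl group (Baeyer–Villiger). Ring B is then cut at C1'–C2' and C5'–C6', which leaves an ethynyl ether on O2 of ring A and 3,5-dibromo-2-pyrone.
- Enabling feature: C2'(Br)–C3'(H)–C4'(Br)–C5'(H) of ring B is the C3–C6 diene of the dibromopyrone, and C1'(O)/C6'(H) are the two carbons of an aryloxyacetylene.
- Further cuts: the O–C≡CH unit goes back to an O–CH2CH2Br ether (from 1,2-dibromoethane), and the ring A bromines to 2-hydroxy-4-methoxybenzaldehyde.
- Forward: ring A is bought and fully substituted first, the two-carbon unit is attached to O2 and taken to the alkyne, and ring B then arises in one cycloaddition with loss of CO2. Last, CHO becomes OH.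
- Stereochemistry: the target has no stereocentre. The Z geometry of a bromovinyl ether and two bridgehead centres of a transient lactone appear on the way and are erased.

Key step: step 8

Assumption: the formyl group is carried as its 1,3-dioxolane from step 3 to step 9, because the potassium acetylide formed in step 6 would add to a free aldehyde. The terminal ynol ether 9 is prepared and used at once.

**Route**

Step 1
Reactants: 1 2-hydroxy-4-methoxybenzaldehyde
Product: 2 3,5-dibromo-2-hydroxy-4-methoxybenzaldehyde
Conditions: Br2 (2.2 equiv), NaOAc, AcOH, rt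
Reagents that add atoms: bromine, BrBr
Why: Electrophilic aromatic bromination; the ortho/para-directing OH and OMe and the meta-directing CHO all point to C3 and C5, so the reaction should stop at the dibromide.

Step 2
Reactants: 2 3,5-dibromo-2-hydroxy-4-methoxybenzaldehyde; 3 1,2-dibromoethane (5 equiv)
Product: 4 3,5-dibromo-2-(2-bromoethoxy)-4-methoxybenzaldehyde
Conditions: K2CO3, DMF, 70 °C
Reagents that add atoms: none
Why: Williamson ether synthesis of an acidic phenoxide with a primary bromide; the excess of 3 should suppress the bis-aryl ether.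

Step 3
Reactants: 4 3,5-dibromo-2-(2-bromoethoxy)-4-methoxybenzaldehyde
Product: 5 2-[3,5-dibromo-2-(2-bromoethoxy)-4-methoxyphenyl]-1,3-dioxolane
Conditions: HOCH2CH2OH, p-TsOH (cat.), PhMe, reflux, Dean–Stark
Reagents that add atoms: ethylene glycol, OCCO
Why: Acid-catalysed acetalisation with azeotropic removal of water; the dioxolane shields the formyl carbon from the alkoxide bases and the acetylide of steps 4 and 6, and the primary bromide is untouched.

Step 4
Reactants: 5 2-[3,5-dibromo-2-(2-bromoethoxy)-4-methoxyphenyl]-1,3-dioxolane
Product: 6 2-[3,5-dibromo-2-(ethenyloxy)-4-methoxyphenyl]-1,3-dioxolane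
Conditions: KOt-Bu (1.5 equiv), THF, 0 °C → rt
Reagents that add atoms: none
Why: E2 dehydrobromination of a 2-bromoethyl aryl ether by a hindered alkoxide, the standard entry to aryl vinyl ethers; acetal and aryl bromides are inert to KOt-Bu at this temperature.

Step 5
Reactants: 6 2-[3,5-dibromo-2-(ethenyloxy)-4-methoxyphenyl]-1,3-dioxolane
Product: 8 2-{3,5-dibromo-2-[(Z)-2-bromoethenyloxy]-4-methoxyphenyl}-1,3-dioxolane, via 1,2-dibromoethyl ether 7 (not isolated)
Conditions: Br2 (1.0 equiv), CH2Cl2, −78 °C; then i-Pr2NEt (3 equiv), −78 °C → 40 °C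
Reagents that add atoms: bromine, BrBr
Why: Electrophilic addition of Br2 to the enol ether gives the α,β-dibromo ether, whose labile α-C–Br bond is lost with a β-proton under amine base, as in the preparation of (Z)-2-bromovinyl ethyl ether, so the Z isomer should predominate; ring A, whose only free position is meta to both oxygens, should not be brominated at −78 °C.

Step 6
Reactants: 8 2-{3,5-dibromo-2-[(Z)-2-bromoethenyloxy]-4-methoxyphenyl}-1,3-dioxolane
Product: 9 2-[3,5-dibromo-2-(ethynyloxy)-4-methoxyphenyl]-1,3-dioxolane
Conditions: KOt-Bu (2.2 equiv), THF, −78 → −20 °C; pH 7 phosphate buffer; used at once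
Reagents that add atoms: none
Why: Anti-periplanar E2 loss of HBr from the (Z)-β-bromo enol ether (the vinyl H on the oxygen-bearing carbon is trans to Br), the classical dehydrohalogenation route to alkoxy- and aryloxyacetylenes; an alkoxide base avoids the halogen–metal exchange that an alkyllithium would cause at the aryl bromides.

Step 7
Reactants: 10 coumalic acid
Product: 11 3,5-dibromo-2H-pyran-2-one
Conditions: NBS (2.5 equiv), LiOAc (cat.), MeCN–H2O, rt
Reagents that add atoms: N-bromosuccinimide, O=C1CCC(=O)N1Br
Why: Bromodecarboxylation at C5 (ipso substitution of the vinylogous carboxylate) followed by electrophilic bromination at the nucleophilic C3 of the pyrone, a known one-pot preparation of this diene.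

Step 8
Reactants: 9 2-[3,5-dibromo-2-(ethynyloxy)-4-methoxyphenyl]-1,3-dioxolane; 11 3,5-dibromo-2H-pyran-2-one (1.5 equiv)
Product: 13 2-[3,5-dibromo-2-(2,4-dibromophenoxy)-4-methoxyphenyl]-1,3-dioxolane, via bridged bicyclic lactone 12 (not isolated)
Conditions: PhMe, BHT (cat.), 100 °C, sealed tube
Reagents that add atoms: none
Why: The electron-rich ethynyl ether and the electron-poor dibromopyrone should combine in an inverse-electron-demand [4+2] cycloaddition across C3 and C6 of the pyrone, and lactone 12 then expels CO2 by a retro-[4+2] driven by aromatisation. The closest known reactions are the benzannulations of 2-pyrones with alkynes, including ynamines and siloxy- or alkoxyalkynes, and the cycloadditions of 3,5-dibromo-2-pyrone with enol ethers. Ring B closes by this intermolecular six-membered cycloaddition, with C1'–C2' and C5'–C6' formed in one asynchronous step. The two bridgehead stereocentres of 12 are lost with the CO2, so the product has none. The step needs regioselectivity: the terminal CH of the ynol ether, which carries the larger HOMO coefficient, should bond to C6, the most electrophilic diene terminus, placing the oxygen-bearing carbon next to C3–Br as seen with enol ethers and this pyrone. Because the alkyne adduct is already at the arene oxidation level, neither loss of the aryloxy group nor loss of HBr can intervene, and ring A with its dioxolane is a spectator.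

Step 9
Reactants: 13 2-[3,5-dibromo-2-(2,4-dibromophenoxy)-4-methoxyphenyl]-1,3-dioxolane
Product: 14 3,5-dibromo-2-(2,4-dibromophenoxy)-4-methoxybenzaldehyde
Conditions: 2 M HCl, THF, rt
Reagents that add atoms: water, O
Why: Acid-catalysed acetal hydrolysis; the diaryl ether, aryl bromides and methyl ether are stable to dilute aqueous acid at room temperature.

Step 10
Reactants: 14 3,5-dibromo-2-(2,4-dibromophenoxy)-4-methoxybenzaldehyde
Product: 16 3,5-dibromo-2-(2,4-dibromophenoxy)-4-methoxyphenol, via aryl formate 15 (not isolated)
Conditions: mCPBA (1.5 equiv), CH2Cl2, rt; then Et3N (cat.), MeOH, rt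
Reagents that add atoms: meta-chloroperoxybenzoic acid, O=C(OO)c1cccc(Cl)c1
Why: Baeyer–Villiger (Dakin-type) oxidation; in the Criegee adduct the aryl group, made electron-rich by the para OMe and ortho OAr groups, should migrate in preference to H, and the formate is cleaved by base-catalysed methanolysis.

**Compound list**

1 | 2-hydroxy-4-methoxybenzaldehyde | COc1ccc(C=O)c(O)c1 | starting material
2 | 3,5-dibromo-2-hydroxy-4-methoxybenzaldehyde | COc1c(Br)cc(C=O)c(O)c1Br | intermediate
3 | 1,2-dibromoethane | BrCCBr | starting material
4 | 3,5-dibromo-2-(2-bromoethoxy)-4-methoxybenzaldehyde | COc1c(Br)cc(C=O)c(OCCBr)c1Br | intermediate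
5 | 2-[3,5-dibromo-2-(2-bromoethoxy)-4-methoxyphenyl]-1,3-dioxolane | COc1c(Br)cc(C2OCCO2)c(OCCBr)c1Br | intermediate
6 | 2-[3,5-dibromo-2-(ethenyloxy)-4-methoxyphenyl]-1,3-dioxolane | COc1c(Br)cc(C2OCCO2)c(OC=C)c1Br | intermediate
7 | 2-[3,5-dibromo-2-(1,2-dibromoethoxy)-4-methoxyphenyl]-1,3-dioxolane (racemic) | COc1c(Br)cc(C2OCCO2)c(OC(Br)CBr)c1Br | intermediate (not isolated)
8 | 2-{3,5-dibromo-2-[(Z)-2-bromoethenyloxy]-4-methoxyphenyl}-1,3-dioxolane | COc1c(Br)cc(C2OCCO2)c(O/C=C\Br)c1Br | intermediate
9 | 2-[3,5-dibromo-2-(ethynyloxy)-4-methoxyphenyl]-1,3-dioxolane | COc1c(Br)cc(C2OCCO2)c(OC#C)c1Br | intermediate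
10 | coumalic acid (2-oxo-2H-pyran-5-carboxylic acid) | O=C(O)c1ccc(=O)oc1 | starting material
11 | 3,5-dibromo-2H-pyran-2-one | O=c1occ(Br)cc1Br | intermediate
12 | 4,7-dibromo-5-[2,4-dibromo-6-(1,3-dioxolan-2-yl)-3-methoxyphenoxy]-2-oxabicyclo[2.2.2]octa-5,7-dien-3-one (racemic) | O=C1OC2C(Br)=CC1(Br)C(Oc3c(C4OCCO4)cc(Br)c(OC)c3Br)=C2 | intermediate (not isolated)
13 | 2-[3,5-dibromo-2-(2,4-dibromophenoxy)-4-methoxyphenyl]-1,3-dioxolane | COc1c(Br)cc(C2OCCO2)c(Oc3ccc(Br)cc3Br)c1Br | intermediate
14 | 3,5-dibromo-2-(2,4-dibromophenoxy)-4-methoxybenzaldehyde | COc1c(Br)cc(C=O)c(Oc2ccc(Br)cc2Br)c1Br | intermediate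
15 | 3,5-dibromo-2-(2,4-dibromophenoxy)-4-methoxyphenyl formate | COc1c(Br)cc(OC=O)c(Oc2ccc(Br)cc2Br)c1Br | intermediate (not isolated)
16 | 3,5-dibromo-2-(2,4-dibromophenoxy)-4-methoxyphenol | COc1c(Br)cc(O)c(Oc2ccc(Br)cc2Br)c1Br | target

**Step count and risks**

Total step count: 10. Longest linear sequence: 9 (steps 1–6, then 8–10); step 7 is the convergent branch.

Steps most likely to fail:

1. Step 8. The terminal ynol ether may oligomerise faster than it adds to the pyrone, the bulky and rather electron-poor aryloxy group may slow the cycloaddition, and the orientation may erode. Fallback, from 2 back to 14, without the cycloaddition: 1,3-dibromobenzene is condensed with iodyl sulfate [(IO)2SO4, from I2 and KIO3 in concentrated H2SO4] and the salt precipitated with NH4Cl as bis(2,4-dibromophenyl)iodonium chloride F1. The potassium phenoxide of 2 (K2CO3, DMF, 80 °C) is then O-arylated by F1 in a metal-free ligand coupling, which should give aldehyde 14 directly and rejoin the route before step 10.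

2. Step 6. The second dehydrobromination may stall, or the terminal ynol ether may be degraded under the basic conditions (attack of alkoxide on the alkyne with release of the phenoxide, oligomerisation of the acetylide). Fallback, from 8 back to 13, keeping the same two ring B bonds: the bromovinyl ether 8 is itself used as the dienophile. Heating with 11 (PhMe, 100 °C) should give, with the same orientation, the tribromo bicyclic lactone F2. Further heating with DBU (xylene, 140 °C) should expel CO2 and then HBr, bromide being a better leaving group than the aryloxide, to give 13.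

3. Step 10. Hydride migration may compete with aryl migration in the Criegee adduct, because the dibrominated ring is a weaker migrating group, and the aldehyde would then be over-oxidised to the benzoic acid. Fallback, from 14 to 16: MeMgBr (THF, −78 °C) adds to the aldehyde to give the secondary alcohol F3, and Dess–Martin periodinane oxidises it to the methyl ketone F4. Baeyer–Villiger oxidation (mCPBA, NaHCO3, CH2Cl2), where the aryl group competes only with methyl, gives the aryl acetate F5, which K2CO3 in MeOH cleaves to 16.

**Further compounds**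

F1 | step 8 | bis(2,4-dibromophenyl)iodonium chloride | Brc1ccc([I+]c2ccc(Br)cc2Br)c(Br)c1.[Cl-]
F2 | step 6 | 2-oxabicyclo[2.2.2]octenone lactone with Br at the bridgehead next to C=O, cis ArO and Br on the saturated bridge, and Br on the alkene (racemic, endo/exo mixture; Ar = 2,4-dibromo-6-(1,3-dioxolan-2-yl)-3-methoxyphenyl) | O=C1OC2C(Br)=CC1(Br)C(Oc3c(C4OCCO4)cc(Br)c(OC)c3Br)C2Br
F3 | step 10 | 1-[3,5-dibromo-2-(2,4-dibromophenoxy)-4-methoxyphenyl]ethanol (racemic) | COc1c(Br)cc(C(C)O)c(Oc2ccc(Br)cc2Br)c1Br
F4 | step 10 | 1-[3,5-dibromo-2-(2,4-dibromophenoxy)-4-methoxyphenyl]ethanone | COc1c(Br)cc(C(C)=O)c(Oc2ccc(Br)cc2Br)c1Br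
F5 | step 10 | 3,5-dibromo-2-(2,4-dibromophenoxy)-4-methoxyphenyl acetate | COc1c(Br)cc(OC(C)=O)c(Oc2ccc(Br)cc2Br)c1Br
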